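Labels: ring A is the cyclopentane Ca (CH bearing isopropenyl), Cb and Cc (CH2), Cd (C(CH3)(OH)), Ce (CH bearing the CH2 link). Ring B is the enolised 2-acylcyclohexane-1,3,5-trione with quaternary Cq (CH3, prenyl) and the link at C-4.
Feature used: in ring A the Ca–Cb bond joins an unfunctionalised CH2 (Cb) to the allylic methine Ca. A primary radical at Cb can therefore add 5-exo to Ca of a Ce–CH=C(CH3)–CH2SO2Ph chain and shed PhSO2•, which closes ring A and creates the isopropenyl group in one event (16 to 19).
Precursor 16: Cd and Ce are set on the open chain by Sharpless epoxidation of Z allylic alcohol 5 and anti opening at C-2 with an isobutenyl copper reagent. Enolate alkylation next to a carbinol carrying CH3 and CH2CH2OR would have no facial bias. Allylic oxidation, sulfinate displacement and iodination finish 16.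
Ring B (32): Cq comes from two successive Fráter–Seebach alkylations of methyl (R)-3-hydroxybutanoate. Two C-acylations and a Dieckmann closure then build the ring, so the acyl-bearing carbon and the free ring carbon are distinct from the start.
Union: reductive Knoevenagel alkylation of 32 at C-4 by ring A aldehyde 21, then desilylation. Ring A (step 13) and ring B (step 22) are made in parallel branches and joined in step 23.

Key step: step 13

Assumption: ring B compounds (32 to 35, F10, F11) are drawn in the enol tautomer of the target SMILES, and the Cq descriptor refers to that tautomer; tautomer exchange does not touch Cq.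
Assumption: (2R)-2-methylbutanoic acid 27 is bought as the single enantiomer, so the sec-butyl stereocentre is purchased and only has to be preserved.

Step 1
Reactants: 1 tert-butyl(but-3-yn-1-yloxy)dimethylsilane; 2 methyl chloroformate
Product: 3 methyl 5-[(tert-butyldimethylsilyl)oxy]pent-2-ynoate
Conditions: n-BuLi, THF, −78 °C; then 2, −78 to 0 °C
Reagents that add atoms: none
Why: Acetylide C-acylation, in which the lithiated terminal alkyne attacks the chloroformate and chloride leaves; the new ester carbon is the future CH2 link and the four chain carbons are the future Ce, Cd, Cc and Cb.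

Step 2
Reactants: 3 methyl 5-[(tert-butyldimethylsilyl)oxy]pent-2-ynoate
Product: 4 methyl (2Z)-5-[(tert-butyldimethylsilyl)oxy]-3-methylpent-2-enoate
Conditions: Me2CuLi (from MeLi and CuI), THF, −78 °C; aq. NH4Cl quench at −78 °C
Reagents that add atoms: lithium dimethylcuprate, [Li+].C[Cu-]C
Why: Organocuprate conjugate addition to an ynoate is a syn carbometalation, so methyl and copper (hydrogen after the cold quench) end cis and the ester ends cis to the CH2CH2OSi chain, which fixes the Z geometry that the anti epoxide opening of step 5 requires.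

Step 3
Reactants: 4 methyl (2Z)-5-[(tert-butyldimethylsilyl)oxy]-3-methylpent-2-enoate
Product: 5 (2Z)-5-[(tert-butyldimethylsilyl)oxy]-3-methylpent-2-en-1-ol
Conditions: i-Bu2AlH (2.2 equiv), CH2Cl2, −78 °C; aq. potassium sodium tartrate
Reagents that add atoms: none
Why: 1,2-Reduction of an enoate to the allylic alcohol by an aluminium hydride leaves the alkene geometry and the silyl ether untouched.

Step 4
Reactants: 5 (2Z)-5-[(tert-butyldimethylsilyl)oxy]-3-methylpent-2-en-1-ol
Product: 6 [(2R,3S)-3-{2-[(tert-butyldimethylsilyl)oxy]ethyl}-3-methyloxiran-2-yl]methanol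
Conditions: Ti(O-i-Pr)4 (10 mol %), D-(−)-diethyl tartrate (12 mol %), t-BuOOH, 4 Å MS, CH2Cl2, −20 °C
Reagents that add atoms: tert-butyl hydroperoxide, CC(C)(C)OO
Why: Sharpless asymmetric epoxidation, in which the D-(−)-tartrate titanium complex delivers oxygen to the alkene face that makes C-2 R and C-3 S (the mirror image of the sense that L-(+)-tartrate shows with Z trisubstituted allylic alcohols), so Cd is set here together with the C-2 centre that is inverted in step 5.

Step 5
Reactants: 6 [(2R,3S)-3-{2-[(tert-butyldimethylsilyl)oxy]ethyl}-3-methyloxiran-2-yl]methanol; 7 (2-methylprop-1-en-1-yl)magnesium bromide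
Product: 8 (2S,3S)-5-[(tert-butyldimethylsilyl)oxy]-3-methyl-2-(2-methylprop-1-en-1-yl)pentane-1,3-diol
Conditions: 7 (4 equiv), CuI (20 mol %), THF–Et2O, −40 to 0 °C; aq. NH4Cl
Reagents that add atoms: none
Why: Copper-catalysed Grignard opening of a trisubstituted 2,3-epoxy alcohol goes by SN2 attack at the secondary C-2 because the fully substituted C-3 is blocked, so Ce is set by inversion and CH2OH and the tertiary OH end in the relation that becomes cis on ring A.

Step 6
Reactants: 8 (2S,3S)-5-[(tert-butyldimethylsilyl)oxy]-3-methyl-2-(2-methylprop-1-en-1-yl)pentane-1,3-diol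
Product: 9 (3S,4S)-4-[(benzyloxy)methyl]-1-[(tert-butyldimethylsilyl)oxy]-3,6-dimethylhept-5-en-3-ol
Conditions: NaH (1.05 equiv), BnBr, n-Bu4NI (cat.), THF, 0 °C to rt
Reagents that add atoms: benzyl bromide, BrCc1ccccc1
Why: Williamson etherification with one equivalent of base benzylates the primary alkoxide much faster than the hindered tertiary alcohol.

Step 7
Reactants: 9 (3S,4S)-4-[(benzyloxy)methyl]-1-[(tert-butyldimethylsilyl)oxy]-3,6-dimethylhept-5-en-3-ol
Product: 10 (2E,4S,5S)-4-[(benzyloxy)methyl]-7-[(tert-butyldimethylsilyl)oxy]-2,5-dimethylhept-2-ene-1,5-diol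
Conditions: SeO2 (0.3 equiv), t-BuOOH, salicylic acid (cat.), CH2Cl2, 0 °C to rt
Reagents that add atoms: tert-butyl hydroperoxide, CC(C)(C)OO
Why: Selenium dioxide allylic oxidation (ene reaction followed by [2,3]-sigmatropic shift) acts at the more substituted alkene terminus and on the methyl group trans to Ce, which should give the E allylic alcohol and leave the Ce–H untouched.

Step 8
Reactants: 10 (2E,4S,5S)-4-[(benzyloxy)methyl]-7-[(tert-butyldimethylsilyl)oxy]-2,5-dimethylhept-2-ene-1,5-diol
Product: 11 (3S,4S,5E)-4-[(benzyloxy)methyl]-7-bromo-1-[(tert-butyldimethylsilyl)oxy]-3,6-dimethylhept-5-en-3-ol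
Conditions: CBr4, PPh3, CH2Cl2, −20 to 0 °C
Reagents that add atoms: carbon tetrabromide, BrC(Br)(Br)Br
Why: In the Appel reaction only the primary allylic alcohol forms an oxyphosphonium salt that bromide can displace by SN2, while the tertiary alcohol stays inert at this temperature and the E alkene keeps it out of reach of the bromide carbon.

Step 9
Reactants: 11 (3S,4S,5E)-4-[(benzyloxy)methyl]-7-bromo-1-[(tert-butyldimethylsilyl)oxy]-3,6-dimethylhept-5-en-3-ol; 12 sodium benzenesulfinate
Product: 13 (3S,4S,5E)-7-(benzenesulfonyl)-4-[(benzyloxy)methyl]-1-[(tert-butyldimethylsilyl)oxy]-3,6-dimethylhept-5-en-3-ol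
Conditions: 12, DMF, rt
Reagents that add atoms: none
Why: SN2 displacement of the primary allylic bromide by the soft sulfur atom of the sulfinate gives the sulfone with the alkene position and geometry retained.

Step 10
Reactants: 13 (3S,4S,5E)-7-(benzenesulfonyl)-4-[(benzyloxy)methyl]-1-[(tert-butyldimethylsilyl)oxy]-3,6-dimethylhept-5-en-3-ol
Product: 14 (3S,4S,5E)-7-(benzenesulfonyl)-4-[(benzyloxy)methyl]-3,6-dimethylhept-5-ene-1,3-diol
Conditions: HF·pyridine, pyridine, THF, 0 °C to rt
Reagents that add atoms: none
Why: Fluoride desilylation under buffered, non-basic conditions frees the Cb alcohol without shifting the allyl sulfone into conjugation, and because the tertiary alcohol is still unprotected no silyl ether has to be spared.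

Step 11
Reactants: 14 (3S,4S,5E)-7-(benzenesulfonyl)-4-[(benzyloxy)methyl]-3,6-dimethylhept-5-ene-1,3-diol
Product: 15 (3S,4S,5E)-7-(benzenesulfonyl)-4-[(benzyloxy)methyl]-1-iodo-3,6-dimethylhept-5-en-3-ol
Conditions: I2, PPh3, imidazole, CH2Cl2, 0 °C
Reagents that add atoms: iodine, II
Why: Appel-type iodination converts only the primary alcohol, since SN2 displacement of the oxyphosphonium group is impossible at the tertiary carbinol.

Step 12
Reactants: 15 (3S,4S,5E)-7-(benzenesulfonyl)-4-[(benzyloxy)methyl]-1-iodo-3,6-dimethylhept-5-en-3-ol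
Product: 16 {[(3S,4S,5E)-7-(benzenesulfonyl)-4-[(benzyloxy)methyl]-1-iodo-3,6-dimethylhept-5-en-3-yl]oxy}triethylsilane
Conditions: Et3SiOTf, 2,6-lutidine, CH2Cl2, −78 to 0 °C
Reagents that add atoms: triethylsilyl trifluoromethanesulfonate, CC[Si](CC)(CC)OS(=O)(=O)C(F)(F)F
Why: Silylation with the silyl triflate and a hindered pyridine base is the standard way to cap a tertiary alcohol, and it tolerates the primary iodide and the allyl sulfone.

Step 13
Reactants: 16 {[(3S,4S,5E)-7-(benzenesulfonyl)-4-[(benzyloxy)methyl]-1-iodo-3,6-dimethylhept-5-en-3-yl]oxy}triethylsilane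
Product: 19 {[(1S,2S,3S)-2-[(benzyloxy)methyl]-1-methyl-3-(prop-1-en-2-yl)cyclopentyl]oxy}triethylsilane, via primary alkyl radical 17 (not isolated), via tertiary sulfonylalkyl radical 18 (not isolated)
Conditions: Bu3SnH (1.3 equiv) and AIBN (0.2 equiv) added by syringe pump, degassed benzene (0.01 M), reflux
Reagents that add atoms: none
Why: Bu3Sn• abstracts iodine from 16 to give the primary radical 17 at Cb, which adds 5-exo-trig to Ca, the CH terminus of the trisubstituted alkene, forming Ca–Cb and closing ring A; the tertiary β-sulfonyl radical 18 then loses PhSO2• by β-scission, which uncovers the isopropenyl group, and PhSO2• takes hydrogen from Bu3SnH to carry the chain. The closest known reaction type is radical 5-exo cyclisation onto allyl sulfones or allyl sulfides with β-elimination of the sulfur radical (addition–fragmentation). The only new stereocentre, Ca, is controlled by the existing Ce and Cd centres through a chair-like transition state in which CH2OBn on Ce and CH3 on Cd are pseudo-equatorial and the silyloxy group, with the smaller conformational demand, is pseudo-axial, and allylic strain between the alkene methyl group cis to Ce and any pseudo-axial group on Ce reinforces this, so the side chain should come out trans to the Ce arm and cis to the Cd methyl (Ca S). Chemoselectivity requires iodine abstraction to outrun tin-radical addition to the allyl sulfone, which the weak primary C–I bond and the hindered Ca secure. Regioselectivity (5-exo over 6-endo) follows from attack at the less substituted alkene carbon, and the fully substituted Cd accelerates closure, so at low stannane concentration cyclisation and fragmentation should outrun hydrogen transfer to 17 or 18.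

Step 14
Reactants: 19 {[(1S,2S,3S)-2-[(benzyloxy)methyl]-1-methyl-3-(prop-1-en-2-yl)cyclopentyl]oxy}triethylsilane
Product: 20 [(1S,2S,5S)-2-methyl-5-(prop-1-en-2-yl)-2-[(triethylsilyl)oxy]cyclopentyl]methanol
Conditions: Na, NH3(l)–THF, −78 °C; solid NH4Cl
Reagents that add atoms: none
Why: Dissolving-metal (Birch-type) cleavage of the benzyl ether proceeds by electron transfer to the arene and loss of the alkoxide, and it spares the isolated 1,1-disubstituted alkene and the silyl ether, whereas hydrogenolysis would saturate the isopropenyl group.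

Step 15
Reactants: 20 [(1S,2S,5S)-2-methyl-5-(prop-1-en-2-yl)-2-[(triethylsilyl)oxy]cyclopentyl]methanol
Product: 21 (1R,2S,5S)-2-methyl-5-(prop-1-en-2-yl)-2-[(triethylsilyl)oxy]cyclopentane-1-carbaldehyde
Conditions: Dess–Martin periodinane, NaHCO3, CH2Cl2, 0 °C to rt
Reagents that add atoms: none
Why: Dess–Martin oxidation under buffered, non-basic conditions stops at the aldehyde and leaves Ce, which already has the more stable trans arrangement to the isopropenyl group, unchanged.

Step 16
Reactants: 22 methyl (3R)-3-hydroxybutanoate; 23 1-bromo-3-methylbut-2-ene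
Product: 24 methyl (2R)-2-[(1R)-1-hydroxyethyl]-5-methylhex-4-enoate
Conditions: LiN(i-Pr)2 (LDA, 2.2 equiv), THF, −78 to −20 °C; 23, DMPU, −78 to 0 °C
Reagents that add atoms: none
Why: In the Fráter–Seebach alkylation the lithium-chelated alkoxide enolate is attacked on the face anti to the carbinol methyl group, which gives the anti (2R,3R) product.

Step 17
Reactants: 24 methyl (2R)-2-[(1R)-1-hydroxyethyl]-5-methylhex-4-enoate
Product: 25 methyl (2S)-2-[(1R)-1-hydroxyethyl]-2,5-dimethylhex-4-enoate
Conditions: LiN(i-Pr)2 (LDA, 2.5 equiv), THF, −78 to 0 °C; MeI, DMPU, −78 to 0 °C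
Reagents that add atoms: iodomethane, CI
Why: In this second Fráter–Seebach alkylation chelation fixes the same enolate geometry and the same open face, so methyl enters where prenyl entered before and Cq is set as 2S, and the order prenyl then methyl is what delivers this configuration from the R hydroxy ester.

Step 18
Reactants: 25 methyl (2S)-2-[(1R)-1-hydroxyethyl]-2,5-dimethylhex-4-enoate
Product: 26 methyl (2S)-2-acetyl-2,5-dimethylhex-4-enoate
Conditions: Dess–Martin periodinane, CH2Cl2, rt
Reagents that add atoms: none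
Why: Dess–Martin oxidation removes the now spent carbinol stereocentre, and Cq cannot epimerise because it carries no hydrogen.

Step 19
Reactants: 27 (2R)-2-methylbutanoic acid
Product: 28 pentafluorophenyl (2R)-2-methylbutanoate
Conditions: C6F5OH, DCC, CH2Cl2, 0 °C to rt
Reagents that add atoms: pentafluorophenol, Oc1c(F)c(F)c(F)c(F)c1F
Why: Carbodiimide esterification without added base gives an active ester without passing through a ketene, so the α-stereocentre is kept.

Step 20
Reactants: 26 methyl (2S)-2-acetyl-2,5-dimethylhex-4-enoate; 28 pentafluorophenyl (2R)-2-methylbutanoate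
Product: 29 methyl (2S,6R)-2,6-dimethyl-2-(3-methylbut-2-en-1-yl)-3,5-dioxooctanoate
Conditions: MgBr2·OEt2 (2.5 equiv), i-Pr2NEt (3 equiv), CH2Cl2, rt
Reagents that add atoms: none
Why: This is a crossed Claisen C-acylation under soft enolisation, in which MgBr2 chelates the β-keto ester, the amine removes a proton from the only enolisable position (the acetyl CH3, future C-2), and the product is held as its magnesium diketonate, which shields the sec-butyl stereocentre from enolisation.

Step 21
Reactants: 29 methyl (2S,6R)-2,6-dimethyl-2-(3-methylbut-2-en-1-yl)-3,5-dioxooctanoate; 30 acetyl chloride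
Product: 31 methyl (2S,6R)-4-acetyl-2,6-dimethyl-2-(3-methylbut-2-en-1-yl)-3,5-dioxooctanoate (triacylmethane, C-4 labile through the enol)
Conditions: MgCl2, pyridine, CH2Cl2, 0 °C; then 30
Reagents that add atoms: none
Why: C-Acylation of the magnesium chelate of a 1,3-diketone with an acid chloride places the acetyl group (future C-3 and C-4 of ring B) on the central carbon (future C-2) rather than on oxygen.

Step 22
Reactants: 31 methyl (2S,6R)-4-acetyl-2,6-dimethyl-2-(3-methylbut-2-en-1-yl)-3,5-dioxooctanoate
Product: 32 (6R)-3,5-dihydroxy-6-methyl-2-[(2R)-2-methylbutanoyl]-6-(3-methylbut-2-en-1-yl)cyclohexa-2,4-dien-1-one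
Conditions: LiN(i-Pr)2 (LDA, 3.3 equiv), THF, −78 to 0 °C; 1 M HCl
Reagents that add atoms: none
Why: In this Dieckmann-type intramolecular Claisen condensation LDA removes the acidic central proton and then a proton of the acetyl CH3 (kinetically favoured over the sec-butyl methine), this terminal carbanion attacks the methyl ester in a 6-exo-trig closure, and because the acyl group sits on C-2 before the ring closes the two flanks of Cq stay distinct and its geometry is carried over (the descriptor changes from S to R by priority only).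

Step 23
Reactants: 21 (1R,2S,5S)-2-methyl-5-(prop-1-en-2-yl)-2-[(triethylsilyl)oxy]cyclopentane-1-carbaldehyde; 32 (6R)-3,5-dihydroxy-6-methyl-2-[(2R)-2-methylbutanoyl]-6-(3-methylbut-2-en-1-yl)cyclohexa-2,4-dien-1-one
Product: 34 triethylsilyl ether of the target, via alkylidene trione 33 (not isolated)
Conditions: Hantzsch ester (diethyl 2,6-dimethyl-1,4-dihydropyridine-3,5-dicarboxylate, 1.2 equiv), L-proline (20 mol %), CH2Cl2, rt
Reagents that add atoms: none
Why: In this three-component reductive Knoevenagel alkylation proline-catalysed condensation at the only free ring carbon C-4 gives the electron-poor alkylidene trione 33, which should take hydride from the Hantzsch ester faster than a second trione can add, while the isolated alkenes are inert and no stereocentre is formed.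

Step 24
Reactants: 34 triethylsilyl ether of the target
Product: 35 (6R)-3,5-dihydroxy-4-{[(1R,2S,5S)-2-hydroxy-2-methyl-5-(prop-1-en-2-yl)cyclopentyl]methyl}-6-methyl-2-[(2R)-2-methylbutanoyl]-6-(3-methylbut-2-en-1-yl)cyclohexa-2,4-dien-1-one (CNP0299585.1)
Conditions: HF·pyridine, pyridine, THF, 0 °C
Reagents that add atoms: none
Why: Fluoride-driven cleavage of the Si–O bond under buffered conditions frees the tertiary alcohol without acid-induced reaction of the enols with the prenyl or isopropenyl group.

Compound list
1 | tert-butyl(but-3-yn-1-yloxy)dimethylsilane | C#CCCO[Si](C)(C)C(C)(C)C | starting material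
2 | methyl chloroformate | COC(=O)Cl | starting material
3 | methyl 5-[(tert-butyldimethylsilyl)oxy]pent-2-ynoate | COC(=O)C#CCCO[Si](C)(C)C(C)(C)C | intermediate
4 | methyl (2Z)-5-[(tert-butyldimethylsilyl)oxy]-3-methylpent-2-enoate | COC(=O)/C=C(/C)CCO[Si](C)(C)C(C)(C)C | intermediate
5 | (2Z)-5-[(tert-butyldimethylsilyl)oxy]-3-methylpent-2-en-1-ol | OC/C=C(/C)CCO[Si](C)(C)C(C)(C)C | intermediate
6 | [(2R,3S)-3-{2-[(tert-butyldimethylsilyl)oxy]ethyl}-3-methyloxiran-2-yl]methanol | OC[C@H]1O[C@@]1(C)CCO[Si](C)(C)C(C)(C)C | intermediate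
7 | (2-methylprop-1-en-1-yl)magnesium bromide | CC(C)=C[Mg]Br | starting material
8 | (2S,3S)-5-[(tert-butyldimethylsilyl)oxy]-3-methyl-2-(2-methylprop-1-en-1-yl)pentane-1,3-diol | CC(C)(C)[Si](C)(C)OCC[C@](C)(O)[C@@H](C=C(C)C)CO | intermediate
9 | (3S,4S)-4-[(benzyloxy)methyl]-1-[(tert-butyldimethylsilyl)oxy]-3,6-dimethylhept-5-en-3-ol | CC(C)(C)[Si](C)(C)OCC[C@](C)(O)[C@@H](C=C(C)C)COCc1ccccc1 | intermediate
10 | (2E,4S,5S)-4-[(benzyloxy)methyl]-7-[(tert-butyldimethylsilyl)oxy]-2,5-dimethylhept-2-ene-1,5-diol | CC(C)(C)[Si](C)(C)OCC[C@](C)(O)[C@@H](/C=C(\C)CO)COCc1ccccc1 | intermediate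
11 | (3S,4S,5E)-4-[(benzyloxy)methyl]-7-bromo-1-[(tert-butyldimethylsilyl)oxy]-3,6-dimethylhept-5-en-3-ol | CC(C)(C)[Si](C)(C)OCC[C@](C)(O)[C@@H](/C=C(\C)CBr)COCc1ccccc1 | intermediate
12 | sodium benzenesulfinate | [Na+].[O-]S(=O)c1ccccc1 | starting material
13 | (3S,4S,5E)-7-(benzenesulfonyl)-4-[(benzyloxy)methyl]-1-[(tert-butyldimethylsilyl)oxy]-3,6-dimethylhept-5-en-3-ol | CC(C)(C)[Si](C)(C)OCC[C@](C)(O)[C@@H](/C=C(\C)CS(=O)(=O)c1ccccc1)COCc1ccccc1 | intermediate
14 | (3S,4S,5E)-7-(benzenesulfonyl)-4-[(benzyloxy)methyl]-3,6-dimethylhept-5-ene-1,3-diol | OCC[C@](C)(O)[C@@H](/C=C(\C)CS(=O)(=O)c1ccccc1)COCc1ccccc1 | intermediate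
15 | (3S,4S,5E)-7-(benzenesulfonyl)-4-[(benzyloxy)methyl]-1-iodo-3,6-dimethylhept-5-en-3-ol | ICC[C@](C)(O)[C@@H](/C=C(\C)CS(=O)(=O)c1ccccc1)COCc1ccccc1 | intermediate
16 | {[(3S,4S,5E)-7-(benzenesulfonyl)-4-[(benzyloxy)methyl]-1-iodo-3,6-dimethylhept-5-en-3-yl]oxy}triethylsilane (key-step precursor) | ICC[C@](C)(O[Si](CC)(CC)CC)[C@@H](/C=C(\C)CS(=O)(=O)c1ccccc1)COCc1ccccc1 | intermediate
17 | primary alkyl radical at Cb formed from 16 by loss of iodine | [CH2]C[C@](C)(O[Si](CC)(CC)CC)[C@@H](/C=C(\C)CS(=O)(=O)c1ccccc1)COCc1ccccc1 | intermediate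
18 | cyclised tertiary β-sulfonylalkyl radical | C[C](CS(=O)(=O)c1ccccc1)[C@H]1CC[C@](C)(O[Si](CC)(CC)CC)[C@@H]1COCc1ccccc1 | intermediate
19 | {[(1S,2S,3S)-2-[(benzyloxy)methyl]-1-methyl-3-(prop-1-en-2-yl)cyclopentyl]oxy}triethylsilane (key-step product) | C=C(C)[C@H]1CC[C@](C)(O[Si](CC)(CC)CC)[C@@H]1COCc1ccccc1 | intermediate
20 | [(1S,2S,5S)-2-methyl-5-(prop-1-en-2-yl)-2-[(triethylsilyl)oxy]cyclopentyl]methanol | C=C(C)[C@H]1CC[C@](C)(O[Si](CC)(CC)CC)[C@@H]1CO | intermediate
21 | (1R,2S,5S)-2-methyl-5-(prop-1-en-2-yl)-2-[(triethylsilyl)oxy]cyclopentane-1-carbaldehyde | C=C(C)[C@H]1CC[C@](C)(O[Si](CC)(CC)CC)[C@@H]1C=O | intermediate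
22 | methyl (3R)-3-hydroxybutanoate | C[C@@H](O)CC(=O)OC | starting material
23 | 1-bromo-3-methylbut-2-ene (prenyl bromide) | CC(C)=CCBr | starting material
24 | methyl (2R)-2-[(1R)-1-hydroxyethyl]-5-methylhex-4-enoate | C[C@@H](O)[C@@H](CC=C(C)C)C(=O)OC | intermediate
25 | methyl (2S)-2-[(1R)-1-hydroxyethyl]-2,5-dimethylhex-4-enoate | C[C@@H](O)[C@@](CC=C(C)C)(C)C(=O)OC | intermediate
26 | methyl (2S)-2-acetyl-2,5-dimethylhex-4-enoate | CC(=O)[C@@](CC=C(C)C)(C)C(=O)OC | intermediate
27 | (2R)-2-methylbutanoic acid | CC[C@@H](C)C(=O)O | starting material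
28 | pentafluorophenyl (2R)-2-methylbutanoate | CC[C@@H](C)C(=O)Oc1c(F)c(F)c(F)c(F)c1F | intermediate
29 | methyl (2S,6R)-2,6-dimethyl-2-(3-methylbut-2-en-1-yl)-3,5-dioxooctanoate | CC[C@@H](C)C(=O)CC(=O)[C@@](CC=C(C)C)(C)C(=O)OC | intermediate
30 | acetyl chloride | CC(=O)Cl | starting material
31 | methyl (2S,6R)-4-acetyl-2,6-dimethyl-2-(3-methylbut-2-en-1-yl)-3,5-dioxooctanoate (C-4 labile through the enol) | CC[C@@H](C)C(=O)C(C(C)=O)C(=O)[C@@](CC=C(C)C)(C)C(=O)OC | intermediate
32 | (6R)-3,5-dihydroxy-6-methyl-2-[(2R)-2-methylbutanoyl]-6-(3-methylbut-2-en-1-yl)cyclohexa-2,4-dien-1-one (ring B) | C1=C(O)[C@@](C)(CC=C(C)C)C(=O)C(C(=O)[C@H](C)CC)=C1O | intermediate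
33 | C-4 alkylidene trione from 21 and 32 (exocyclic alkene geometry not defined, both forms are reduced to 34) | C=C(C)[C@H]1CC[C@](C)(O[Si](CC)(CC)CC)[C@@H]1C=C1C(=O)[C@@](C)(CC=C(C)C)C(=O)C(C(=O)[C@H](C)CC)=C1O | intermediate
34 | triethylsilyl ether of the target | C=C(C)[C@H]1CC[C@](C)(O[Si](CC)(CC)CC)[C@@H]1CC1=C(O)[C@@](C)(CC=C(C)C)C(=O)C(C(=O)[C@H](C)CC)=C1O | intermediate
35 | (6R)-3,5-dihydroxy-4-{[(1R,2S,5S)-2-hydroxy-2-methyl-5-(prop-1-en-2-yl)cyclopentyl]methyl}-6-methyl-2-[(2R)-2-methylbutanoyl]-6-(3-methylbut-2-en-1-yl)cyclohexa-2,4-dien-1-one | C=C(C)[C@H]1CC[C@](C)(O)[C@@H]1CC1=C(O)[C@@](C)(CC=C(C)C)C(=O)C(C(=O)[C@H](C)CC)=C1O | target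

Total step count: 24.
Longest linear sequence: 17 (steps 1 to 15, 23, 24). The ring B branch has six linear steps (16 to 18, 20 to 22) plus step 19.
Stereocentres:
- Cd is set in step 4.
- Ce is set in step 5.
- Ca is set in step 13.
- Cq is set in steps 16 and 17.
- The sec-butyl centre is bought with 27.
- Any minor enantiomer of either branch becomes a diastereomer of 34 and should be removable by chromatography at that stage.

Steps most likely to fail

1. Step 13. Three processes could defeat it:
- hydrogen transfer from the stannane to the primary radical before ring closure;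
- attack of the tin radical on the allyl sulfone, which breaks the chain;
- insufficient facial selectivity at Ca.

Fallback (sets out from 9, returns at 19): the sulfone is dispensed with, and the alkene is regenerated by loss of a hydrogen atom instead of a sulfonyl radical. HF·pyridine frees the primary alcohol of 9 and gives the 1,3-diol F1. I2, PPh3 and imidazole convert it into the iodo alcohol F2. Et3SiOTf with 2,6-lutidine gives the triethylsilyl ether F3, which keeps the isobutenyl group as radical acceptor. A cobaloxime-catalysed alkyl Heck-type cyclisation follows (Co(dmgH)2(py)Cl, i-Pr2NEt, MeCN, blue light). Monovalent cobalt displaces iodide, light homolyses the Co–C bond, and the Cb radical closes Ca–Cb 5-exo through the same chair. Divalent cobalt then takes one of the six accessible methyl hydrogens of the tertiary radical. This should favour isopropenyl over the tetrasubstituted isopropylidene isomer and give 19 with neither a hydride source nor a tin radical present.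

2. Step 23. Condensation of the hindered α-branched aldehyde may be slow. That would leave time for enamine-mediated epimerisation at Ce, β-elimination of the silanolate, or double addition of the trione to the alkylidene.

Fallback (sets out from 21 and 29, returns at 34): ring B is closed around the link instead of being alkylated. Wittig reaction of 21 with methyl (triphenylphosphoranylidene)acetate gives the E enoate F4. Conjugate reduction with [(Ph3P)CuH]6 gives the saturated ester F5 without touching the isopropenyl group. LiOH gives the acid F6, and 1-chloro-N,N,2-trimethylprop-1-en-1-amine gives the acid chloride F7 under neutral conditions. C-Acylation of the magnesium chelate of 29 (MgCl2, pyridine) with F7 gives the triacylmethane F8. In F8 the CH2 next to the new ketone is the future C-4 and already carries the link. LDA then closes this carbon onto the methyl ester as in step 22 and delivers 34 directly.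

3. Step 22. Three processes could defeat it:
- incomplete second deprotonation of the triacylmethane;
- loss of the acetyl group by retro-Claisen cleavage;
- proton loss at the sec-butyl methine, leading to epimerisation.

Fallback (sets out from 29, returns at 32): an ester is added as an activating group on the future C-4, so that the closure runs through a soft, doubly stabilised enolate. 29 is C-acylated (MgCl2, pyridine) with methyl 3-chloro-3-oxopropanoate to give the malonyl triketone F9. NaH in THF closes the β-keto ester carbon onto the hindered ester and gives the ring B methyl ester F10. LiOH hydrolysis gives the vinylogous β-keto acid F11, which loses CO2 on mild acidification and gives 32.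

Further compounds
F1 | step 13 | (3S,4S)-4-[(benzyloxy)methyl]-3,6-dimethylhept-5-ene-1,3-diol | OCC[C@](C)(O)[C@@H](C=C(C)C)COCc1ccccc1
F2 | step 13 | (3S,4S)-4-[(benzyloxy)methyl]-1-iodo-3,6-dimethylhept-5-en-3-ol | ICC[C@](C)(O)[C@@H](C=C(C)C)COCc1ccccc1
F3 | step 13 | {[(3S,4S)-4-[(benzyloxy)methyl]-1-iodo-3,6-dimethylhept-5-en-3-yl]oxy}triethylsilane | ICC[C@](C)(O[Si](CC)(CC)CC)[C@@H](C=C(C)C)COCc1ccccc1
F4 | step 23 | methyl (2E)-3-[(1R,2S,5S)-2-methyl-5-(prop-1-en-2-yl)-2-[(triethylsilyl)oxy]cyclopentyl]prop-2-enoate | C=C(C)[C@H]1CC[C@](C)(O[Si](CC)(CC)CC)[C@@H]1/C=C/C(=O)OC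
F5 | step 23 | methyl 3-[(1R,2S,5S)-2-methyl-5-(prop-1-en-2-yl)-2-[(triethylsilyl)oxy]cyclopentyl]propanoate | C=C(C)[C@H]1CC[C@](C)(O[Si](CC)(CC)CC)[C@@H]1CCC(=O)OC
F6 | step 23 | 3-[(1R,2S,5S)-2-methyl-5-(prop-1-en-2-yl)-2-[(triethylsilyl)oxy]cyclopentyl]propanoic acid | C=C(C)[C@H]1CC[C@](C)(O[Si](CC)(CC)CC)[C@@H]1CCC(=O)O
F7 | step 23 | 3-[(1R,2S,5S)-2-methyl-5-(prop-1-en-2-yl)-2-[(triethylsilyl)oxy]cyclopentyl]propanoyl chloride | C=C(C)[C@H]1CC[C@](C)(O[Si](CC)(CC)CC)[C@@H]1CCC(=O)Cl
F8 | step 23 | triacylmethane from 29 and F7 (central carbon labile through the enol) | C=C(C)[C@H]1CC[C@](C)(O[Si](CC)(CC)CC)[C@@H]1CCC(=O)C(C(=O)[C@H](C)CC)C(=O)[C@@](CC=C(C)C)(C)C(=O)OC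
F9 | step 22 | malonyl triketone from 29 and methyl 3-chloro-3-oxopropanoate (central carbon labile through the enol) | CC[C@@H](C)C(=O)C(C(=O)CC(=O)OC)C(=O)[C@@](CC=C(C)C)(C)C(=O)OC
F10 | step 22 | methyl ester of ring B 4-carboxylic acid (32 with CO2CH3 at C-4) | COC(=O)C1=C(O)[C@@](C)(CC=C(C)C)C(=O)C(C(=O)[C@H](C)CC)=C1O
F11 | step 22 | ring B 4-carboxylic acid (32 with CO2H at C-4) | OC(=O)C1=C(O)[C@@](C)(CC=C(C)C)C(=O)C(C(=O)[C@H](C)CC)=C1O
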